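**Plan**
1. The benzyl ether is cut last. The quinone ring is read as an oxidised, aromatised cyclohexenetetrol: C1(=O)–C2(OMe)–C3(OMe)–C4(=O) are four contiguous oxygen-bearing carbons (C4 to C1 of 2,3-di-O-methyl-D-glucose), and C5=C6 is the only ring bond with no oxygen on either atom, an olefin that ring-closing metathesis can make.
2. The next cut is the C4–C5 bond (Nozaki–Hiyama–Kishi), giving a sugar enal (from a 6-bromoglucoside by zinc fragmentation) and the alkenyl triflate of a 3-acetylchroman.
3. Forward: ring A is oxygenated (Elbs), the pyran ring is closed by oxa-Michael/aldol annulation with acrolein, the two fragments are joined, the carbocycle is closed by metathesis, oxidation and tautomerisation turn it into the quinone, and hydrogenolysis ends the route.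
4. The one stereocentre (chroman C3, S in the target) comes from Ru-BINAP hydrogenation of the chromene-3-carboxylic acid; the sugar stereocentres are sacrificial and vanish on aromatisation.

Key step: step 12

Assumption: Ru(OAc)2[(S)-BINAP] is taken to deliver the (3R)-acid 8; if the sense of induction is the opposite, the (R)-ligand is used and nothing else changes. The CIP descriptor of chroman C3 switches from R (8–12) to S (17–24) only because the priority of the attached carbon changes; the spatial arrangement is the same throughout.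

**Step 1**
Reactants: 1 2-hydroxy-3,4-dimethoxybenzaldehyde
Product: 3 2,5-dihydroxy-3,4-dimethoxybenzaldehyde, via aryl sulfate 2 (not isolated)
Conditions: K2S2O8, 10% aq NaOH, 0 °C to rt; then aq HCl, 80 °C
Reagents that add atoms: potassium peroxodisulfate, [K+].[K+].[O-]S(=O)(=O)OOS(=O)(=O)[O-]
Why: Elbs persulfate oxidation: the phenoxide attacks the peroxide oxygen through its free para carbon (C5), and acid hydrolysis of the aryl sulfate frees the second phenol, as in the classical conversion of salicylaldehyde into gentisaldehyde.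

**Step 2**
Reactants: 3 2,5-dihydroxy-3,4-dimethoxybenzaldehyde
Product: 4 5-(benzyloxy)-2-hydroxy-3,4-dimethoxybenzaldehyde
Conditions: BnBr (1.0 equiv), NaHCO3, KI (cat.), MeCN, 60 °C
Reagents that add atoms: benzyl bromide, BrCc1ccccc1
Why: Williamson etherification in which the C2 hydroxyl, hydrogen-bonded to the formyl group, stays unreacted under a weak base, so only the C5 hydroxyl is benzylated.

**Step 3**
Reactants: 4 5-(benzyloxy)-2-hydroxy-3,4-dimethoxybenzaldehyde; 5 acrolein
Product: 6 6-(benzyloxy)-7,8-dimethoxy-2H-chromene-3-carbaldehyde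
Conditions: K2CO3 (cat.), 1,4-dioxane, reflux
Reagents that add atoms: none
Why: Domino oxa-Michael addition of the phenoxide to acrolein and intramolecular aldol condensation onto the aryl aldehyde, the standard route from salicylaldehydes to 2H-chromene-3-carbaldehydes.

**Step 4**
Reactants: 6 6-(benzyloxy)-7,8-dimethoxy-2H-chromene-3-carbaldehyde
Product: 7 6-(benzyloxy)-7,8-dimethoxy-2H-chromene-3-carboxylic acid
Conditions: NaClO2, NaH2PO4, 2-methyl-2-butene, t-BuOH/H2O, rt
Reagents that add atoms: sodium chlorite, [Na+].[O-]Cl=O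
Why: Pinnick oxidation of the enal to the acid, with the alkene scavenging hypochlorous acid so that the electron-rich ring is not chlorinated.

**Step 5**
Reactants: 7 6-(benzyloxy)-7,8-dimethoxy-2H-chromene-3-carboxylic acid
Product: 8 (3R)-6-(benzyloxy)-7,8-dimethoxy-3,4-dihydro-2H-chromene-3-carboxylic acid
Conditions: Ru(OAc)2[(S)-BINAP] (1 mol%), H2 (30 bar), MeOH, 40 °C
Reagents that add atoms: none
Why: Carboxylate-directed Ru-BINAP asymmetric hydrogenation of an α,β-unsaturated acid, known for 2H-chromene-3-carboxylic acids; the chiral ligand sets C3 by selecting the alkene face, and the homogeneous catalyst leaves the benzyl ether alone.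

**Step 6**
Reactants: 8 (3R)-chroman-3-carboxylic acid
Product: 10 1-[(3R)-6-(benzyloxy)-7,8-dimethoxy-3,4-dihydro-2H-chromen-3-yl]ethan-1-one, via dilithium gem-diolate 9 (not isolated)
Conditions: MeLi (2.2 equiv), Et2O, 0 °C; then inverse quench into cold 1 M HCl
Reagents that add atoms: methyllithium, [Li]C
Why: Addition of methyllithium to the lithium carboxylate stops at the dilithium gem-diolate, which gives the methyl ketone only on quench, so no tertiary alcohol forms and the α-stereocentre, never enolised, is kept.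

**Step 7**
Reactants: 10 methyl ketone
Product: 12 1-[(3R)-6-(benzyloxy)-7,8-dimethoxy-3,4-dihydro-2H-chromen-3-yl]ethenyl trifluoromethanesulfonate, via potassium enolate 11 (not isolated)
Conditions: KHMDS, THF, −78 °C; then PhNTf2, −78 to 0 °C
Reagents that add atoms: N-phenyl-bis(trifluoromethanesulfonimide), O=S(=O)(N(c1ccccc1)S(=O)(=O)C(F)(F)F)C(F)(F)F
Why: Kinetic deprotonation with a bulky amide base at −78 °C occurs at the methyl group and not at the hindered C3 methine, so O-triflation gives the terminal enol triflate without touching the stereocentre.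

**Step 8**
Reactants: 13 methyl 4,6-O-[(R)-benzylidene]-α-D-glucopyranoside
Product: 14 methyl 4,6-O-[(R)-benzylidene]-2,3-di-O-methyl-α-D-glucopyranoside
Conditions: NaH, MeI, DMF, 0 °C to rt
Reagents that add atoms: iodomethane, CI
Why: Double Williamson methylation of the two free hydroxyls (C2 and C3) of the benzylidene-protected glucoside.

**Step 9**
Reactants: 14 methyl 4,6-O-benzylidene-2,3-di-O-methyl-α-D-glucopyranoside
Product: 15 methyl 4-O-benzoyl-6-bromo-6-deoxy-2,3-di-O-methyl-α-D-glucopyranoside
Conditions: NBS, BaCO3, PhCl, reflux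
Reagents that add atoms: N-bromosuccinimide, O=C1CCC(=O)N1Br
Why: Hanessian–Hullar reaction: radical bromination at the acetal carbon, ionisation to the benzoxonium ion and attack of bromide at the primary C6 give the 6-bromo 4-benzoate in one operation.

**Step 10**
Reactants: 15 methyl 4-O-benzoyl-6-bromo-6-deoxy-2,3-di-O-methyl-α-D-glucopyranoside
Product: 16 (2R,3S,4R)-2,3-dimethoxy-1-oxohex-5-en-4-yl benzoate (4-O-benzoyl-5,6-dideoxy-2,3-di-O-methyl-D-xylo-hex-5-enose)
Conditions: activated Zn dust, EtOH/H2O 19:1, reflux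
Reagents that add atoms: none
Why: Bernet–Vasella reductive fragmentation: zinc inserts into the C6–Br bond and the C5–O5 bond breaks, releasing the C5=C6 alkene and the C1 aldehyde with C2–C4 untouched.

**Step 11**
Reactants: 12 alkenyl triflate; 16 sugar enal
Product: 17 (4S,5S,6R)-2-[(3S)-6-(benzyloxy)-7,8-dimethoxy-3,4-dihydro-2H-chromen-3-yl]-3-hydroxy-4,5-dimethoxyocta-1,7-dien-6-yl benzoate, both C3 carbinol epimers, C4–C6 as C2–C4 of 16
Conditions: CrCl2 (4 equiv), NiCl2 (1 mol%), DMF, rt
Reagents that add atoms: none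
Why: Nozaki–Hiyama–Kishi coupling: oxidative addition of the enol triflate to zerovalent nickel, transmetalation to trivalent chromium and addition of the alkenylchromium to the aldehyde only (benzoate and ethers are inert); the new carbinol centre forms as a mixture of epimers, which is harmless because it is oxidised later.

**Step 12**
Reactants: 17 octa-1,7-diene
Product: 18 4-hydroxy-5,6-dimethoxy-3-[(3S)-6-(benzyloxy)-7,8-dimethoxy-3,4-dihydro-2H-chromen-3-yl]cyclohex-2-en-1-yl benzoate, both C4 epimers, C1/C6/C5 as C4/C3/C2 of 16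
Conditions: second-generation Grubbs catalyst RuCl2(=CHPh)(H2IMes)(PCy3) (10 mol%), CH2Cl2 (0.005 M), 40 °C
Reagents that add atoms: none
Why: Ring-closing olefin metathesis: the ruthenium benzylidene exchanges onto the monosubstituted vinyl group next to the benzoate, [2+2] cycloaddition of this alkylidene onto the 1,1-disubstituted alkene gives a ruthenacyclobutane, and cycloreversion releases the cyclohexene and Ru=CH2, with ethene leaving as gas. The closest known reaction type is the ring-closing metathesis of sugar-derived octa-1,7-diene-3,4,5,6-tetrol derivatives to conduritols, including cases that form trisubstituted ring alkenes. The one ring closed is the six-membered carbocycle, closed by metathesis of two terminal alkenes at what becomes quinone C5=C6; the ring can only hold a cis alkene, so alkene geometry is not an issue. No new stereocentre is formed, and both carbinol epimers should cyclise and converge later. The selectivity needed is ring closure over intermolecular cross-metathesis through the unhindered vinyl group; it is secured by high dilution, by the four contiguous sp3 carbons that hold the alkenes 1,7 to each other, and by the benzoate, which also suppresses ruthenium hydride isomerisation of the vinyl carbinol to an ethyl ketone.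

**Step 13**
Reactants: 18 cyclohexenyl benzoate
Product: 19 2-[(3S)-6-(benzyloxy)-7,8-dimethoxy-3,4-dihydro-2H-chromen-3-yl]-5,6-dimethoxycyclohex-2-ene-1,4-diol, both C1 epimers, trans-5,6-dimethoxy
Conditions: K2CO3 (cat.), MeOH, rt
Reagents that add atoms: none
Why: Base-catalysed transesterification of the benzoate frees the second allylic alcohol; nothing else in 18 reacts with K2CO3 in methanol.

**Step 14**
Reactants: 19 cyclohexenediol
Product: 22 5-[(3S)-6-(benzyloxy)-7,8-dimethoxy-3,4-dihydro-2H-chromen-3-yl]-2,3-dimethoxycyclohexa-2,5-diene-1,4-dione, via enedione 20 (not isolated), via hydroquinone 21 (not isolated)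
Conditions: Dess–Martin periodinane (3.5 equiv), CH2Cl2, 0 °C to rt; then p-TsOH·H2O (0.2 equiv), rt
Reagents that add atoms: none
Why: Dess–Martin oxidation of both allylic carbinols gives the cyclohex-2-ene-1,4-dione, whose two methoxy-bearing CH groups are each α to a carbonyl, so acid-catalysed double enolisation (the known tautomerisation of cyclohex-2-ene-1,4-diones to hydroquinones) aromatises the ring and the remaining periodinane oxidises the hydroquinone to the quinone; acid is chosen over base to disfavour β-elimination of methanol and to leave chroman C3–H alone.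

**Step 15**
Reactants: 22 benzyl-protected quinone
Product: 24 5-[(3S)-6-hydroxy-7,8-dimethoxy-3,4-dihydro-2H-chromen-3-yl]-2,3-dimethoxycyclohexa-2,5-diene-1,4-dione, via leuco hydroquinone 23 (not isolated)
Conditions: H2 (1 atm), 10% Pd/C, EtOAc, rt; then N2 purge, filtration, air, silica gel, rt
Reagents that add atoms: none
Why: Hydrogenolysis of the aryl benzyl ether on Pd/C also reduces the quinone to its hydroquinone, and autoxidation of the electron-rich 2,3-dimethoxyhydroquinone by air returns the quinone while the less easily oxidised ring A phenol stays as it is.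

**Compound list**
1 | 2-hydroxy-3,4-dimethoxybenzaldehyde | O=Cc1ccc(OC)c(OC)c1O | starting material
2 | potassium 3-formyl-4-hydroxy-5,6-dimethoxyphenyl sulfate | O=Cc1cc(OS(=O)(=O)[O-])c(OC)c(OC)c1O.[K+] | intermediate
3 | 2,5-dihydroxy-3,4-dimethoxybenzaldehyde | O=Cc1cc(O)c(OC)c(OC)c1O | intermediate
4 | 5-(benzyloxy)-2-hydroxy-3,4-dimethoxybenzaldehyde | O=Cc1cc(OCc2ccccc2)c(OC)c(OC)c1O | intermediate
5 | acrolein (prop-2-enal) | C=CC=O | starting material
6 | 6-(benzyloxy)-7,8-dimethoxy-2H-chromene-3-carbaldehyde | O=CC1=Cc2cc(OCc3ccccc3)c(OC)c(OC)c2OC1 | intermediate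
7 | 6-(benzyloxy)-7,8-dimethoxy-2H-chromene-3-carboxylic acid | OC(=O)C1=Cc2cc(OCc3ccccc3)c(OC)c(OC)c2OC1 | intermediate
8 | (3R)-6-(benzyloxy)-7,8-dimethoxy-3,4-dihydro-2H-chromene-3-carboxylic acid | OC(=O)[C@H]1COc2c(cc(OCc3ccccc3)c(OC)c2OC)C1 | intermediate
9 | dilithium 1-[(3R)-6-(benzyloxy)-7,8-dimethoxy-3,4-dihydro-2H-chromen-3-yl]ethane-1,1-diolate | [Li+].[Li+].CC([O-])([O-])[C@H]1COc2c(cc(OCc3ccccc3)c(OC)c2OC)C1 | intermediate
10 | 1-[(3R)-6-(benzyloxy)-7,8-dimethoxy-3,4-dihydro-2H-chromen-3-yl]ethan-1-one | CC(=O)[C@H]1COc2c(cc(OCc3ccccc3)c(OC)c2OC)C1 | intermediate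
11 | potassium 1-[(3R)-6-(benzyloxy)-7,8-dimethoxy-3,4-dihydro-2H-chromen-3-yl]ethen-1-olate | [K+].[O-]C(=C)[C@H]1COc2c(cc(OCc3ccccc3)c(OC)c2OC)C1 | intermediate
12 | 1-[(3R)-6-(benzyloxy)-7,8-dimethoxy-3,4-dihydro-2H-chromen-3-yl]ethenyl trifluoromethanesulfonate | C=C(OS(=O)(=O)C(F)(F)F)[C@H]1COc2c(cc(OCc3ccccc3)c(OC)c2OC)C1 | intermediate
13 | methyl 4,6-O-[(R)-benzylidene]-α-D-glucopyranoside | CO[C@H]1O[C@@H]2CO[C@@H](c3ccccc3)O[C@H]2[C@H](O)[C@H]1O | starting material
14 | methyl 4,6-O-[(R)-benzylidene]-2,3-di-O-methyl-α-D-glucopyranoside | CO[C@H]1O[C@@H]2CO[C@@H](c3ccccc3)O[C@H]2[C@H](OC)[C@H]1OC | intermediate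
15 | methyl 4-O-benzoyl-6-bromo-6-deoxy-2,3-di-O-methyl-α-D-glucopyranoside | CO[C@H]1O[C@H](CBr)[C@@H](OC(=O)c2ccccc2)[C@H](OC)[C@H]1OC | intermediate
16 | (2R,3S,4R)-2,3-dimethoxy-1-oxohex-5-en-4-yl benzoate | O=C[C@H](OC)[C@@H](OC)[C@H](OC(=O)c1ccccc1)C=C | intermediate
17 | 2-[(3S)-6-(benzyloxy)-7,8-dimethoxychroman-3-yl]-3-hydroxy-4,5-dimethoxyocta-1,7-dien-6-yl benzoate (C3 epimers; C4–C6 as in 16) | C=C([C@H]1COc2c(cc(OCc3ccccc3)c(OC)c2OC)C1)C(O)[C@H](OC)[C@@H](OC)[C@H](OC(=O)c1ccccc1)C=C | intermediate
18 | 4-hydroxy-5,6-dimethoxy-3-[(3S)-6-(benzyloxy)-7,8-dimethoxychroman-3-yl]cyclohex-2-en-1-yl benzoate (C4 epimers) | OC1[C@H](OC)[C@@H](OC)[C@H](OC(=O)c2ccccc2)C=C1[C@H]3COc4c(cc(OCc5ccccc5)c(OC)c4OC)C3 | intermediate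
19 | 2-[(3S)-6-(benzyloxy)-7,8-dimethoxychroman-3-yl]-5,6-dimethoxycyclohex-2-ene-1,4-diol (C1 epimers, trans-5,6) | OC1[C@H](OC)[C@@H](OC)[C@H](O)C=C1[C@H]2COc3c(cc(OCc4ccccc4)c(OC)c3OC)C2 | intermediate
20 | 2-[(3S)-6-(benzyloxy)-7,8-dimethoxychroman-3-yl]-trans-5,6-dimethoxycyclohex-2-ene-1,4-dione | O=C1[C@H](OC)[C@@H](OC)C(=O)C=C1[C@H]2COc3c(cc(OCc4ccccc4)c(OC)c3OC)C2 | intermediate
21 | 5-[(3S)-6-(benzyloxy)-7,8-dimethoxychroman-3-yl]-2,3-dimethoxybenzene-1,4-diol | COc1c(O)cc([C@H]2COc3c(cc(OCc4ccccc4)c(OC)c3OC)C2)c(O)c1OC | intermediate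
22 | 5-[(3S)-6-(benzyloxy)-7,8-dimethoxychroman-3-yl]-2,3-dimethoxycyclohexa-2,5-diene-1,4-dione | COC1=C(OC)C(=O)C([C@H]2COc3c(cc(OCc4ccccc4)c(OC)c3OC)C2)=CC1=O | intermediate
23 | 5-[(3S)-6-hydroxy-7,8-dimethoxychroman-3-yl]-2,3-dimethoxybenzene-1,4-diol | COc1c(O)cc([C@H]2COc3c(cc(O)c(OC)c3OC)C2)c(O)c1OC | intermediate
24 | 5-[(3S)-6-hydroxy-7,8-dimethoxy-3,4-dihydro-2H-chromen-3-yl]-2,3-dimethoxycyclohexa-2,5-diene-1,4-dione | COC1=C(OC)C(=O)C([C@H]2COc3c(cc(O)c(OC)c3OC)C2)=CC1=O | target

**Step count and risks**
Total: 15 steps. Longest linear sequence: 12 steps (1–7, then 11–15); the sugar branch (8–10) has 3 steps.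

Steps most likely to fail:

Step 14. The first enol of enedione 20 may expel methanol from the neighbouring carbon (β-elimination) faster than it enolises a second time, which would lose a methoxy group; prolonged acid could also erode chroman C3. The fallback replaces the one-pot acid tautomerisation by kinetic silyl trapping of each enol. It sets out from 19: buffered Dess–Martin oxidation (NaHCO3, 2.4 equiv of oxidant) should give 20, now isolated. TMSOTf/Et3N in CH2Cl2 at −78 °C should silylate both enols as they form, giving the aromatic bis(trimethylsilyl) ether F1. Methanolysis (MeOH, citric acid) should give 21, and Ag2O in Et2O should oxidise it to 22, where the route is rejoined.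

Step 12. Ring closure onto the hindered 1,1-disubstituted alkene may be slower than dimerisation through the vinyl group or catalyst decay. The fallback gives up closure at C5=C6 and builds the ring by the known squarate ring expansion. It sets out from 12: hexamethylditin with Pd(PPh3)4 (zerovalent palladium) and LiCl in THF should give the alkenylstannane F2. Tin–lithium exchange with MeLi and addition to dimethyl squarate at −78 °C should give the 4-alkenyl-4-hydroxycyclobutenone F3. Heating in p-xylene at 140 °C (4π ring opening to the alkenylketene, 6π electrocyclisation, tautomerisation) should give 21, and Ag2O should oxidise it to 22, where the route is rejoined.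

Step 11. Oxidative addition of the α-branched enol triflate to nickel may be sluggish, and the α,β-dialkoxy aldehyde may eliminate or decompose while it waits. The fallback replaces the chromium/nickel coupling by a polar alkenyllithium addition to a lactol. It sets out from 10 and 16: 10 with 2,4,6-triisopropylbenzenesulfonyl hydrazide (cat. HCl, THF) should give the trisylhydrazone F4, and 16 with K2CO3/MeOH should give the lactol F5. Shapiro reaction of F4 (n-BuLi, 2.2 equiv, −78 to 0 °C) should give the alkenyllithium, which is added to the lithium salt of F5 to give the diene diol F6. Ring-closing metathesis of F6 with the same catalyst as in step 12 should give 19, where the route is rejoined.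

**Further compounds**
F1 | step 14 | 5-[(3S)-6-(benzyloxy)-7,8-dimethoxychroman-3-yl]-2,3-dimethoxy-1,4-bis(trimethylsilyloxy)benzene | COc1c(O[Si](C)(C)C)cc([C@H]2COc3c(cc(OCc4ccccc4)c(OC)c3OC)C2)c(O[Si](C)(C)C)c1OC
F2 | step 12 | {1-[(3R)-6-(benzyloxy)-7,8-dimethoxychroman-3-yl]ethenyl}trimethylstannane | C=C([Sn](C)(C)C)[C@H]1COc2c(cc(OCc3ccccc3)c(OC)c2OC)C1
F3 | step 12 | 4-{1-[(3S)-6-(benzyloxy)-7,8-dimethoxychroman-3-yl]ethenyl}-4-hydroxy-2,3-dimethoxycyclobut-2-en-1-one (C4 epimers) | COC1=C(OC)C(O)(C(=C)[C@H]2COc3c(cc(OCc4ccccc4)c(OC)c3OC)C2)C1=O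
F4 | step 11 | N'-{1-[(3S)-6-(benzyloxy)-7,8-dimethoxychroman-3-yl]ethylidene}-2,4,6-triisopropylbenzenesulfonohydrazide | CC(=NNS(=O)(=O)c1c(C(C)C)cc(C(C)C)cc1C(C)C)[C@H]1COc2c(cc(OCc3ccccc3)c(OC)c2OC)C1
F5 | step 11 | 5,6-dideoxy-2,3-di-O-methyl-D-xylo-hex-5-enofuranose (anomers) | OC1O[C@H](C=C)[C@H](OC)[C@H]1OC
F6 | step 11 | 2-[(3S)-6-(benzyloxy)-7,8-dimethoxychroman-3-yl]-4,5-dimethoxyocta-1,7-diene-3,6-diol (C3 epimers; C4–C6 as in 16) | C=C([C@H]1COc2c(cc(OCc3ccccc3)c(OC)c2OC)C1)C(O)[C@H](OC)[C@@H](OC)[C@H](O)C=C
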